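**Assumption (one line):** the presumed biosynthesis is N1-acylation of N4-acetylspermidine by a (2E,4Z,6E,8R)-8-hydroxydeca-2,4,6-trienoyl unit followed by conjugate addition of N8 to C3 (spermidine N1/N4/N8 and acid C1–C10 numbering used below; target C3 = ring C2, both centres R); (R)-pent-1-yn-3-ol is taken as a catalogue chemical.

## Retrosynthetic overview

1. The only ring (13-membered lactam) is closed last at C3–N8 by a catalyst-controlled macrocyclising aza-Michael addition of the free N8 amine onto the N1-trienamide; this step sets C3.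
2. The seco-trienamide comes from a Suzuki coupling (C5–C6) of a (2E,4Z)-5-iododienamide with an (E)-alkenylboronate; C8 is bought in as (R)-pent-1-yn-3-ol.
3. The iododienamide comes from a one-pot half-reduction/Horner–Wadsworth–Emmons reaction (C2=C3) of ethyl (Z)-3-iodoacrylate with the phosphonoacetamide of the polyamine.
4. The differentiated polyamine (N1 free, N4 acetyl, N8 Boc) comes from N-Boc-putrescine, acrylonitrile, acetylation and nitrile hydrogenation.
5. Ring order: one ring only, formed in the final step.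

## Route

Step 1
Reactants: 1 tert-butyl N-(4-aminobutyl)carbamate; 2 acrylonitrile
Product: 4 tert-butyl N-[4-[acetyl(2-cyanoethyl)amino]butyl]carbamate, via the N-(2-cyanoethyl) secondary amine 3 (not isolated)
Conditions: 2 (1.05 equiv), MeOH, 0 °C to rt, 16 h; evaporate; Ac2O (1.2 equiv), Et3N (1.5 equiv), CH2Cl2, 0 °C to rt
Reagents that add atoms: acetic anhydride, CC(=O)OC(C)=O
Why: aza-Michael addition of the primary amine to acrylonitrile stops at mono-cyanoethylation with one equivalent in methanol, and the new secondary amine is then N-acetylated in the same flask while the Boc-NH stays inert.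

Step 2
Reactants: 4 tert-butyl N-[4-[acetyl(2-cyanoethyl)amino]butyl]carbamate
Product: 5 tert-butyl N-[4-[acetyl(3-aminopropyl)amino]butyl]carbamate
Conditions: H2 (4 bar), Raney Ni, 7 M NH3 in MeOH, rt, 12 h
Reagents that add atoms: none
Why: heterogeneous nitrile hydrogenation gives the primary amine (ammonia suppresses secondary-amine formation); the carbamate and tertiary acetamide are not reduced.

Step 3
Reactants: 5 tert-butyl N-[4-[acetyl(3-aminopropyl)amino]butyl]carbamate; 6 2-(diethoxyphosphoryl)acetic acid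
Product: 7 tert-butyl N-[4-[acetyl-[3-[[2-(diethoxyphosphoryl)acetyl]amino]propyl]amino]butyl]carbamate
Conditions: DIC (1.1 equiv), Oxyma (1.0 equiv), CH2Cl2, 0 °C to rt
Reagents that add atoms: none
Why: carbodiimide amide coupling at the only free amine (N1) installs C1–C2 as a Horner–Wadsworth–Emmons reagent.

Step 4
Reactants: 7 tert-butyl N-[4-[acetyl-[3-[[2-(diethoxyphosphoryl)acetyl]amino]propyl]amino]butyl]carbamate; 8 ethyl (Z)-3-iodoprop-2-enoate
Product: 10 tert-butyl N-[4-[acetyl-[3-[[(2E,4Z)-5-iodopenta-2,4-dienoyl]amino]propyl]amino]butyl]carbamate, via (Z)-3-iodoacrolein 9 (not isolated)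
Conditions: 8, i-Bu2AlH (1.05 equiv), CH2Cl2, −78 °C, 30 min; then lithium salt of 7 [LiN(SiMe3)2 (1.05 equiv), THF, −78 °C] added, −78 °C to rt, 3 h, dark
Reagents that add atoms: none
Why: half-reduction of the ester gives the aluminium hemiacetal of the Z-iodoenal, which is trapped in situ by Horner–Wadsworth–Emmons olefination before it can isomerise, so C2=C3 forms E (amide-stabilised phosphonate) and the Z-iodoalkene is retained.

Step 5
Reactants: 11 (R)-pent-1-yn-3-ol
Product: 12 (R,E)-1-(4,4,5,5-tetramethyl-1,3,2-dioxaborolan-2-yl)pent-1-en-3-ol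
Conditions: B2pin2 (1.1 equiv), CuCl (5 mol%), P(p-tolyl)3 (6 mol%), NaOt-Bu (15 mol%), MeOH (2 equiv), THF, rt, 6 h
Reagents that add atoms: bis(pinacolato)diboron, CC1(C)OB(OC1(C)C)B1OC(C)(C)C(C)(C)O1
Why: copper-catalysed formal hydroboration (syn borylcupration with boron on the terminal carbon, then protonolysis by methanol) gives the E-alkenylboronate; the purchased carbinol centre (future C8, R) is not touched.

Step 6
Reactants: 10 tert-butyl N-[4-[acetyl-[3-[[(2E,4Z)-5-iodopenta-2,4-dienoyl]amino]propyl]amino]butyl]carbamate; 12 (R,E)-1-(4,4,5,5-tetramethyl-1,3,2-dioxaborolan-2-yl)pent-1-en-3-ol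
Product: 13 tert-butyl N-[4-[acetyl-[3-[[(2E,4Z,6E,8R)-8-hydroxydeca-2,4,6-trienoyl]amino]propyl]amino]butyl]carbamate
Conditions: PdCl2(dppf) (5 mol%), K3PO4 (3 equiv), THF/H2O 9:1, rt, dark, 6 h
Reagents that add atoms: none
Why: Suzuki–Miyaura coupling of an alkenyl iodide with an alkenylboronate proceeds with retention at both alkenes at room temperature, giving the 2E,4Z,6E triene with the free hydroxyl, amide and Boc groups tolerated.

Step 7
Reactants: 13 tert-butyl N-[4-[acetyl-[3-[[(2E,4Z,6E,8R)-8-hydroxydeca-2,4,6-trienoyl]amino]propyl]amino]butyl]carbamate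
Product: 15 (2E,4Z,6E,8R)-N-[3-[acetyl(4-aminobutyl)amino]propyl]-8-hydroxydeca-2,4,6-trienamide, via the bis(trimethylsilyl) intermediate 14 (not isolated)
Conditions: TMSOTf (3 equiv), 2,6-lutidine (4 equiv), CH2Cl2, 0 °C, 30 min; MeOH, 0 °C to rt; aq. NaHCO3
Reagents that add atoms: none
Why: buffered silyl-triflate Boc cleavage (Boc to silyl carbamate with loss of isobutene, then methanolysis and decarboxylation) frees N8 without protic acid, which would ionise the trienyl carbinol; the transient O-silyl ether is cleaved in the same methanolysis.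

Step 8
Reactants: 15 (2E,4Z,6E,8R)-N-[3-[acetyl(4-aminobutyl)amino]propyl]-8-hydroxydeca-2,4,6-trienamide
Product: 16 (2R)-9-acetyl-2-[(1Z,3E,5R)-5-hydroxyhepta-1,3-dien-1-yl]-1,5,9-triazacyclotridecan-4-one
Conditions: bifunctional iminophosphorane–thiourea organocatalyst (BIMP type, from (S)-tert-leucine and P(4-MeOC6H4)3; 15 mol%), THF/toluene 1:1, 5 mM, 40 °C, 72 h, argon
Reagents that add atoms: none
Why: Proposed new method: a 13-membered ring-closing, face-selective aza-Michael addition of N8 to C3 of the unactivated trienamide, in which the catalyst thiourea hydrogen-bonds the amide carbonyl and the iminophosphorane relays the N–H proton to C2, so that closure is 1,4 (the 4Z and 6E alkenes are untouched) and C3 is set R by catalyst control, the remote C8 centre giving no bias (the sense of induction is not predictable from precedent, so the mirror-image catalyst is used if it proves opposite); the closest known reaction type is bifunctional iminophosphorane-catalysed enantioselective sulfa- and oxa-Michael addition to unactivated α,β-unsaturated amides.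

## Compound list

1 | tert-butyl N-(4-aminobutyl)carbamate | CC(C)(C)OC(=O)NCCCCN | starting material
2 | acrylonitrile | C=CC#N | starting material
3 | tert-butyl N-[4-(2-cyanoethylamino)butyl]carbamate (not isolated) | CC(C)(C)OC(=O)NCCCCNCCC#N | intermediate
4 | tert-butyl N-[4-[acetyl(2-cyanoethyl)amino]butyl]carbamate | CC(C)(C)OC(=O)NCCCCN(CCC#N)C(C)=O | intermediate
5 | tert-butyl N-[4-[acetyl(3-aminopropyl)amino]butyl]carbamate | CC(C)(C)OC(=O)NCCCCN(CCCN)C(C)=O | intermediate
6 | 2-(diethoxyphosphoryl)acetic acid | CCOP(=O)(CC(=O)O)OCC | starting material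
7 | tert-butyl N-[4-[acetyl-[3-[[2-(diethoxyphosphoryl)acetyl]amino]propyl]amino]butyl]carbamate | CCOP(=O)(CC(=O)NCCCN(CCCCNC(=O)OC(C)(C)C)C(C)=O)OCC | intermediate
8 | ethyl (Z)-3-iodoprop-2-enoate | CCOC(=O)/C=C\I | starting material
9 | (Z)-3-iodoprop-2-enal (not isolated; present as its aluminium ethyl hemiacetal) | O=C/C=C\I | intermediate
10 | tert-butyl N-[4-[acetyl-[3-[[(2E,4Z)-5-iodopenta-2,4-dienoyl]amino]propyl]amino]butyl]carbamate | I/C=C\C=C\C(=O)NCCCN(CCCCNC(=O)OC(C)(C)C)C(C)=O | intermediate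
11 | (R)-pent-1-yn-3-ol | CC[C@@H](O)C#C | starting material
12 | (R,E)-1-(4,4,5,5-tetramethyl-1,3,2-dioxaborolan-2-yl)pent-1-en-3-ol | CC[C@@H](O)/C=C/B1OC(C)(C)C(C)(C)O1 | intermediate
13 | tert-butyl N-[4-[acetyl-[3-[[(2E,4Z,6E,8R)-8-hydroxydeca-2,4,6-trienoyl]amino]propyl]amino]butyl]carbamate | CC[C@@H](O)/C=C/C=C\C=C\C(=O)NCCCN(CCCCNC(=O)OC(C)(C)C)C(C)=O | intermediate
14 | trimethylsilyl N-[4-[acetyl-[3-[[(2E,4Z,6E,8R)-8-(trimethylsilyloxy)deca-2,4,6-trienoyl]amino]propyl]amino]butyl]carbamate (not isolated) | CC[C@@H](O[Si](C)(C)C)/C=C/C=C\C=C\C(=O)NCCCN(CCCCNC(=O)O[Si](C)(C)C)C(C)=O | intermediate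
15 | (2E,4Z,6E,8R)-N-[3-[acetyl(4-aminobutyl)amino]propyl]-8-hydroxydeca-2,4,6-trienamide | CC[C@@H](O)/C=C/C=C\C=C\C(=O)NCCCN(CCCCN)C(C)=O | intermediate
16 | (2R)-9-acetyl-2-[(1Z,3E,5R)-5-hydroxyhepta-1,3-dien-1-yl]-1,5,9-triazacyclotridecan-4-one | CC[C@@H](O)/C=C/C=C\[C@H]1CC(=O)NCCCN(C(C)=O)CCCCN1 | target

## Step count and risks

Total steps: 8. Longest linear sequence: 7 (steps 1, 2, 3, 4, 6, 7, 8); step 5 is a one-step branch.

**Most likely to fail, first: step 8.** A secondary trienamide is a poor acceptor, 1,6- or 1,8-addition and Z-to-E scrambling are possible, and the facial control is unprecedented for a free alkylamine. The fallback sets out from 15 and comes back at 16. It gives up asymmetric induction and relies on reversible closure, separation and recycling. Compound 15 is heated without chiral catalyst in MeOH/H2O 4:1 (5 mM, 60 °C), where the amine-to-enamide addition is assisted by the protic medium and is reversible. This gives 16 together with its C3 epimer, (2S)-9-acetyl-2-[(1Z,3E,5R)-5-hydroxyhepta-1,3-dien-1-yl]-1,5,9-triazacyclotridecan-4-one F1. Because C8 is fixed, the two are diastereomers and are separated by reverse-phase HPLC. F1 is returned to the same conditions (retro-aza-Michael to 15, then re-closure), so material converges on 16 over repeated cycles.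

**Second: step 4.** The Z-iodoenal may isomerise or polymerise before olefination, and the secondary phosphonoacetamide may react sluggishly. The fallback sets out from 7 (with 11 for the other half) and comes back at 13; it makes the 4Z alkene by alkyne semi-reduction. Compound 7 is condensed with commercial 3-(trimethylsilyl)propynal (LiCl, DBU, MeCN, 0 °C) to the silyl enynamide tert-butyl N-[4-[acetyl-[3-[[(E)-5-(trimethylsilyl)pent-2-en-4-ynoyl]amino]propyl]amino]butyl]carbamate F2. Desilylation (K2CO3, MeOH) gives the terminal enynamide tert-butyl N-[4-[acetyl-[3-[[(E)-pent-2-en-4-ynoyl]amino]propyl]amino]butyl]carbamate F3. Compound 11 is converted by hydrozirconation–iodination (Cp2Zr(H)Cl 2.2 equiv, THF; then I2) into (R,E)-1-iodopent-1-en-3-ol F4. Sonogashira coupling of F3 with F4 (Pd(PPh3)4, CuI, i-Pr2NH, THF, rt) gives the dienynamide tert-butyl N-[4-[acetyl-[3-[[(2E,6E,8R)-8-hydroxydeca-2,6-dien-4-ynoyl]amino]propyl]amino]butyl]carbamate F5. Cis semi-reduction of the alkyne with zinc activated by Cu(OAc)2 and AgNO3 (MeOH/H2O, rt) then gives 13.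

**Third: step 7.** The silyl triflate may ionise or isomerise the hydroxy-triene. The fallback sets out from 10 and comes back at 15; it switches to a carbamate that is removed under neutral conditions. The acid-stable iodide 10 is deprotected (TFA/CH2Cl2, 0 °C) to (2E,4Z)-N-[3-[acetyl(4-aminobutyl)amino]propyl]-5-iodopenta-2,4-dienamide F6, kept as its trifluoroacetate salt. It is reprotected at once (allyl chloroformate, NaHCO3, THF/H2O) as allyl N-[4-[acetyl-[3-[[(2E,4Z)-5-iodopenta-2,4-dienoyl]amino]propyl]amino]butyl]carbamate F7. Coupling of F7 with 12 under the step 6 conditions gives allyl N-[4-[acetyl-[3-[[(2E,4Z,6E,8R)-8-hydroxydeca-2,4,6-trienoyl]amino]propyl]amino]butyl]carbamate F8. Deallylation with Pd(PPh3)4 (5 mol%) and morpholine in THF at rt releases 15.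

## Further compounds

F1 | step 8 | (2S)-9-acetyl-2-[(1Z,3E,5R)-5-hydroxyhepta-1,3-dien-1-yl]-1,5,9-triazacyclotridecan-4-one | CC[C@@H](O)/C=C/C=C\[C@@H]1CC(=O)NCCCN(C(C)=O)CCCCN1
F2 | step 4 | tert-butyl N-[4-[acetyl-[3-[[(E)-5-(trimethylsilyl)pent-2-en-4-ynoyl]amino]propyl]amino]butyl]carbamate | C[Si](C)(C)C#C/C=C/C(=O)NCCCN(CCCCNC(=O)OC(C)(C)C)C(C)=O
F3 | step 4 | tert-butyl N-[4-[acetyl-[3-[[(E)-pent-2-en-4-ynoyl]amino]propyl]amino]butyl]carbamate | C#C/C=C/C(=O)NCCCN(CCCCNC(=O)OC(C)(C)C)C(C)=O
F4 | step 4 | (R,E)-1-iodopent-1-en-3-ol | CC[C@@H](O)/C=C/I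
F5 | step 4 | tert-butyl N-[4-[acetyl-[3-[[(2E,6E,8R)-8-hydroxydeca-2,6-dien-4-ynoyl]amino]propyl]amino]butyl]carbamate | CC[C@@H](O)/C=C/C#C/C=C/C(=O)NCCCN(CCCCNC(=O)OC(C)(C)C)C(C)=O
F6 | step 7 | (2E,4Z)-N-[3-[acetyl(4-aminobutyl)amino]propyl]-5-iodopenta-2,4-dienamide | I/C=C\C=C\C(=O)NCCCN(CCCCN)C(C)=O
F7 | step 7 | allyl N-[4-[acetyl-[3-[[(2E,4Z)-5-iodopenta-2,4-dienoyl]amino]propyl]amino]butyl]carbamate | I/C=C\C=C\C(=O)NCCCN(CCCCNC(=O)OCC=C)C(C)=O
F8 | step 7 | allyl N-[4-[acetyl-[3-[[(2E,4Z,6E,8R)-8-hydroxydeca-2,4,6-trienoyl]amino]propyl]amino]butyl]carbamate | CC[C@@H](O)/C=C/C=C\C=C\C(=O)NCCCN(CCCCNC(=O)OCC=C)C(C)=O
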